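Readings and results are calculated on assumed constants; noise was put on by code.

The pitfall in curves like these was to call them first order in electrophile and stop there, since a decay that looks exponential can hide a second reagent falling in step with the first.

| flask | electrophile | free base | protonated nucleophile | remark | time |
|---|---|---|---|---|---|
| dusk | 0.050 M | 0.14 M | 0.055 M | run made earlier |  |
| noon | 0.050 M | 0.26 M | 0.055 M | run made earlier |  |
| alder | 0.050 M | 0.100 M | 0.0550 M |  | 8.0 d |
| oak | 0.050 M | 0.150 M | 0.0550 M |  | 8.0 d |
| birch | 0.050 M | 0.230 M | 0.0550 M |  | 8.0 d |

- dusk (time / d: electrophile / %, product / %): 0.625: 95.1, 3.8; 1.04: 89.6, 9.0; 1.67: 86.3, 17.3; 3.00: 71.9, 29.3; 5.00: 57.7, 41.8; 8.00: 44.0, 57.3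
- noon (time / d: electrophile / %, product / %): 0.625: 93.7, 7.2; 1.04: 87.4, 12.8; 1.67: 80.1, 22.6; 3.00: 63.8, 36.9; 5.00: 46.0, 53.6; 8.00: 32.8, 69.5

(standard deviation of a reading: 1 percentage point)

1. part of the electrophile that has reacted at the end, alder
2. part of the electrophile that has reacted at the end, oak
3. part of the electrophile that has reacted at the end, birch
4. what raising the concentration of free base from its lowest to its highest value here does to the part of the electrophile that has reacted (changes below 5 percentage points count as none) (it falls / it rises / no change)

- a reading or a percentage of product counts all its forms, free or not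

I built a ladder from the readings. On the fastest rung stood whatever lies between electrophile and product: at the first dusk reading, 0.625 d, the two already summed to 98.9%, so I saw no hold-up. Next came the fall of electrophile, with a pseudo-first-order half-life in dusk of 6.75 d, slower than that first reading. The readings have no column for free base, so in my reckoning I held it at its charge, as a simplification and not as a rung of the ladder.

The first-order constants of noon and dusk differ by a factor of 1.36, and the root of their free base ratio is 1.36. Electrophile A and protonated nucleophile C were charged nearly equal, so a root of their product would also look first order. I supposed C is spent one for one with A and wrote −dA/dt = g√(ACF), with A and C in units of the electrophile charge and F, the free base, in units of dusk's. This integrates in closed form: S = √A + √C decays as exp(−g√F t/2), and √A is the mean of S and (A−C)/S.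

Dusk gave 0.0955 d⁻¹ and noon 0.0941 d⁻¹, so I carried their mean, 0.0948 d⁻¹, the pace g of this clock. My reckoning gave 49.6% for alder, 57.0% for oak and 65.1% for birch.

The forecast, saying “With only two base levels, I can't distinguish these”, gave 50%, 58% and 65%, and it rises.

The flasks gave 49.9%, 58.3% and 66.7%: it rises, by 17 percentage points.

    nucleophile + acid set free ⇌ protonated nucleophile, settled at all times (K = 80000 L mol⁻¹)
    acid set free + free base ⇌ salt of the base (K = 52000 L mol⁻¹, k = 28.0 L mol⁻¹ h⁻¹)
    electrophile + nucleophile ⇌ acid set free + product (K = 0.550, k = 1.20 L mol⁻¹ h⁻¹)
    nucleophile ⇌ dormant form (K = 0.350, k = 0.190 h⁻¹)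
    crystals ⇌ product, rate k5*(cs5 - [product]) while solid is left; crystals form when [product] > cs5 (solubility = 2.80 mM, k = 0.780 h⁻¹)

Birch's answer moved by 5 points with protonated nucleophile at 0.0468 M or 0.0650 M, other charges and the time held. With g, those two charges give 60.1% and 70.4%, on either side of my 65.1%.

A neighbour of birch was charged with 0.20 M of electrophile. There g gives 26.8% reacted. The computed flask gave 26.8%.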